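| flask | starting material | catalyst | remark | time |
|---|---|---|---|---|
| midnight | 10 mM | 1 mM | run made earlier |  |
| summer | 10 mM | 0.50 mM | run made earlier |  |
| autumn | 10 mM | 0.75 mM | run made earlier |  |
| alder | 10 mM (fed, over 25.0 min) | 1.0 mM | a stirred flask in which starting material is dosed at a steady rate over 25.0 min without added volume, worked up at 25 min | 25 min |
| cedar | 10 mM | 1.0 mM | one stirred flow tank at steady state, fed with the mixture as stated, mean residence time 25 min |  |
| birch | 10 mM | 1.0 mM | everything together in a closed stirred flask, run for 25 min | 25 min |

| run | time / min | target / % |
|---|---|---|
| midnight | 2.00 | 6.3 |
| midnight | 3.00 | 8.3 |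
| midnight | 6.00 | 14.8 |
| midnight | 10.0 | 19.9 |
| midnight | 15.0 | 22.9 |
| midnight | 25.0 | 25.0 |
| summer | 2.50 | 3.4 |
| summer | 5.00 | 7.4 |
| summer | 8.00 | 9.3 |
| summer | 10.0 | 11.1 |
| summer | 12.0 | 11.2 |
| summer | 15.0 | 12.7 |
| autumn | 2.50 | 5.5 |
| autumn | 5.00 | 9.6 |
| autumn | 8.00 | 13.1 |
| autumn | 10.0 | 15.3 |
| autumn | 12.0 | 16.5 |
| autumn | 15.0 | 17.5 |

(scatter of a reading: 0.5 percentage points)

- the stated concentrations are those of everything mixed, before any reaction; amounts are the same in each set-up
- steps under discussion: starting material -> side product; starting material + catalyst -> catalyst + target
- the feed brings no volume worth counting
- the earlier runs were made in a closed, stirred flask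

- the set-up with the highest amount of target at the outlet or at the end, in percent of the starting material put in ("none" if the first two lie within 2 percentage points) (alder / cedar / birch / none)
- amount of target at the outlet or at the end, in percent of the starting material put in, alder
- amount of target at the outlet or at the end, in percent of the starting material put in, cedar
- amount of target at the outlet or at the end, in percent of the starting material put in, birch

**Easy step.** The easy step is to read the top of the midnight run: a closed flask with [catalyst] at 1 mM reaches 25.0% of target at 25.0 min. I follow one molecule of starting material to a fork. It goes by itself to side product, or with catalyst to target. Each exit as written takes one molecule of starting material, so [starting material] cancels from the odds and [catalyst] stays in them. The rise to 14.8% at 6.00 min reads as a mean lifetime of 6.69 min. With what is unreacted at the top allowed for, the top reads 25.6%. This is the fork share, the chance that one molecule ends as target, the usual selectivity.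

**Bench rule.** The bench rule says that, with [catalyst] held and both exits as written, target equals the fork share once molecules have stayed long against their lifetime, whatever the vessel. Birch has the charge of the midnight run and lasts 25 min, which is 3.74 lifetimes, so I expect 25.0%.

**Its border.** The rule stops where the stay is short, and the same ratio shows where. For cedar, at a mean residence time of 25 min, I reckon one part unreacted for every 3.74 parts reacted, and so 20.2% of target. Alder is fed for 25.0 min, and its latest molecules have had less than one lifetime, so I reckon 18.9%. I put birch first.

**The forecast.** The forecast gives 19% for alder, 20.2% for cedar and 25% for birch, and names birch as best, holding that “selectivity is fixed at about 25.6% and dosing gains nothing”.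

**The result.** The flasks give 18.8% for alder, 20.6% for cedar and 26.0% for birch, so birch leads, as forecast.

    starting material → side product (k = 0.0909 min⁻¹)
    starting material + catalyst → catalyst + target (k = 33.9 L mol⁻¹ min⁻¹)

**The fork again.** In birch the side step uses starting material 2.7 times as fast as the target step at the start, and 2.7 times as fast at 25.0 min. A neighbouring flask, birch read at 6.0 min, still holds 47.3% of its starting material, so the fork share read from the midnight run, 25.6%, of the reacted part gives 13.5% of target, and that flask stands at 14.3%.

The data are calculated on assumed constants, noise included.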